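I wanted to know how much target stood in this flask at 6.0 h, and which step taken then would raise it most.

in all of them: starting material 0.10 M; catalyst 0.94 mol%
- summer: reagent 1.2 equiv; second substrate 0.50 equiv; protic impurity 0.030 M; the very flask that is asked about, followed so far
- flask: reagent 1.20 equiv; second substrate 0.500 equiv; protic impurity 0.0300 M; time 6.0 h

- summer (time / h: target / %, starting material / %): 0.833: 58, 33; 2.00: 50, 28; 4.00: 43, 20; 6.00: 43, 27

(readings scatter by 2 percentage points)

- delta: at 6.0 h take out 90% of the target then present, then wait 2.0 h
- alpha: at 6.0 h add reagent, 100% of the amount charged, then wait 2.0 h
- epsilon: change nothing and wait 2.0 h more
- beta: at 6.0 h add catalyst, 50.0% of the amount charged, then wait 2.0 h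

* target, in percent of the starting material first charged, at 6.0 h
* what to do for the largest gain in target; "none" if nothing gains more than 2 percentage points (delta / alpha / epsilon / beta / none)
* target present, with what was taken out counted in, in percent of the starting material first charged, after delta
* target present, with what was taken out counted in, in percent of the starting material first charged, after beta

- removed target is counted in
- additions bring no volume worth counting

Starting material fell fast and then stopped at about a quarter of its charge. I took the second substrate as a rival for the reagent, on equal terms, and folded the charges into one number, the cover: the reagent charged over the starting material and second substrate together.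

cover = charged [reagent] / (charged [starting material] + charged [second substrate]) = 0.800

Below one, the reagent is the limiting reagent, and each substrate keeps the uncovered part:

starting material left = 20.0%

The last 3 readings average 25.0%, so the cover described the stop fairly, with somewhat more left than it says.

But one number was not enough. Between 0.833 h and 6.00 h the target readings fell from 58% to 43%, although the starting material readings fell too, from 33% to 27%, and 30.0% of the charge was unaccounted for at 6.00 h. The cover tells how much reacted, not how much stays target.

So I took 43% for now, with its scatter. Catalyst leaves the cover unchanged, so I expected beta to do no better than waiting, and both to lose a little. Alpha gives a new cover on what remains: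

added reagent / (starting material left + second substrate left) = 3.24

That is above one, so alpha could bring up to 27% more, less what drains away. I chose alpha, and expected delta to gain only if the unaccounted part returned.

The forecast gave 42% now, 42% after delta and 48% after beta, and chose beta: “That looks like catalyst death, probably from the protic impurity, rather than reagent shortage”.

The flask held 39.6%; the best step was alpha, gaining 16 percentage points, while delta gave 49.7% counted and beta 38.2%.

    starting material + reagent + catalyst → catalyst + target (k = 580 M⁻² min⁻¹)
    second substrate + reagent + catalyst → catalyst + second product (k = 810 M⁻² min⁻¹)
    2 reagent → self-condensation product (k = 0.0280 M⁻¹ min⁻¹)
    second substrate + protic impurity → quenched substrate (k = 0.180 M⁻¹ min⁻¹)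
    target ⇌ isomer of the product (K = 1.00, k = 0.00430 min⁻¹)

In this flask reagent stood at 0.818% of its charge at 3.00 h and 0.0480% at 6.00 h, with catalyst at 100% of its charge and starting material at 25.3%. At that time target was made more slowly than it was used up, at 0.0413 of that rate. The neighbour flask with 0.720 equiv of reagent has a cover of 0.480, which leaves 52.0%, and it held 55.8% of its starting material at 6.00 h.

The earlier runs and the new flask were computed on assumed constants.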